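**Plan**

Numbering: ring B = C1 (CO2Me), C2 (OH), C3 (Me), C4 (O-acyl), C5 (Me), C6 (Me). Ring A = C1' (C=O), C2' (OH), C3' (Me), C4' (OMe), C5' (Cl), C6' (Me).
Cuts: first the depside bond between the C4 oxygen and the C1' carbonyl, giving a ring B phenol and a ring A acid. Then C5-C6 and C1-C2 of ring B are cut together in one retro-Diels-Alder operation.
Enabling feature: C2-C3-C4-C5 of ring B holds both oxygens in a 1,3-relation plus two methyls, which is the chain of methyl 2-methyl-3-oxopentanoate as its bis(silyl) dienol ether. C1-C6, with its ester and methyl, is methyl but-2-ynoate, and its alkyne level lets the adduct aromatise by simple loss of methanol.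
Forward: the keto ester is methylated and silylated twice, and the cycloaddition closes ring B, the only ring made. Ring A comes from atraric acid (C5' chlorination, C4' O-methylation, saponification), and the two halves are esterified last.
Stereochemistry: the target has no stereocentre and no stereogenic double bond. Only the 3Z geometry of the diene matters (for reactivity), and it should come from allylic strain in the γ-deprotonation.

Key step: step 4

Remark on the chemistry: the silyl enol ether of step 2 is expected as an E/Z mixture and the cycloadduct of step 4 as a diastereomer mixture, so both are written without descriptors. The ketene acetal geometry of the diene is drawn in one form only for definiteness. All of these elements are erased further on.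

**Route**

Step 1
Reactants: 1 methyl 3-oxopentanoate
Product: 2 methyl 2-methyl-3-oxopentanoate (racemic, configurationally labile)
Conditions: MeI (1.05 equiv), K2CO3, acetone, reflux
Reagents that add atoms: iodomethane, CI
Why: This is a classical β-keto ester alkylation in which K2CO3 removes only the doubly activated C2-H and the enolate is C-methylated by MeI in an SN2 reaction, a near-stoichiometric charge of MeI holding back a second methylation.

Step 2
Reactants: 2 methyl 2-methyl-3-oxopentanoate
Product: 3 methyl 2-methyl-3-(trimethylsilyloxy)pent-2-enoate (E/Z mixture)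
Conditions: TMSCl (1.5 equiv), Et3N (1.5 equiv), toluene, rt, 2-3 d; filtration under Ar
Reagents that add atoms: chlorotrimethylsilane, C[Si](C)(C)Cl
Why: O-silylation of a β-keto ester enol with an amine base is the standard first stage on the way to 1,3-bis(silyloxy)dienes, it tolerates a C2 alkyl group, and precipitation of the ammonium salt from toluene drives it forward.

Step 3
Reactants: 3 methyl 2-methyl-3-(trimethylsilyloxy)pent-2-enoate
Product: 5 (1Z,3Z)-1-methoxy-2-methyl-1,3-bis(trimethylsilyloxy)penta-1,3-diene, via lithium dienolate 4 (not isolated)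
Conditions: LiN(iPr)2 (LDA, 1.2 equiv), THF, -78 °C; then TMSCl (1.3 equiv), -78 °C to rt; hexane, filtration under Ar, used crude
Reagents that add atoms: chlorotrimethylsilane, C[Si](C)(C)Cl
Why: Kinetic γ-deprotonation of the β-silyloxy enoate at its only acidic site (the CH2 of the ethyl group) gives the extended dienolate 4, which is silylated on oxygen (silyl ketene acetal formation), and allylic strain against the C2 methyl should turn the terminal methyl away from C2, that is to the 3Z isomer.

Step 4
Reactants: 5 (1Z,3Z)-1-methoxy-2-methyl-1,3-bis(trimethylsilyloxy)penta-1,3-diene; 6 methyl but-2-ynoate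
Product: 9 methyl 2,4-dihydroxy-3,5,6-trimethylbenzoate, via cyclohexa-1,4-diene cycloadduct 7 (not isolated), via bis(trimethylsilyl) ether 8 (not isolated)
Conditions: 5 (2 equiv), 6 (1 equiv), neat, sealed tube under Ar, 120 °C, 24-48 h; then 1 M HCl, THF, rt
Reagents that add atoms: none
Why: The reaction is a normal-electron-demand but strongly asynchronous Diels-Alder cycloaddition in which the CH(Me) terminus of 5, fed with electron density by all three oxygens, bonds first to the electrophilic β-carbon of 6 (C5-C6), after which the ketene acetal carbon closes onto the ester-bearing α-carbon (C1-C2) to give 7. Loss of methanol across C2 and C5 of 7 gives the aromatic bis(silyl) ether 8, and dilute acid then frees both phenols. The closest known reaction type is the cycloaddition-aromatisation of 1,1,3-trioxygenated buta-1,3-dienes with alkynoates, β-alkyl ynoates included, which delivers resorcylates. Ring B, the only ring closed, arises as a six-membered carbocycle by an intermolecular [4+2] closure, and the two sp3 carbons of 7 (C2 and C5) become trigonal again, so no stereocentre needs control. The selectivity needed is regiochemical and rests on the matched polarisation of the two partners, which puts the future C2 oxygen next to C1; from the mixed silyl methyl ketal it is the methoxy group that leaves, as is usual for mixed vinylketene acetals, so C2 ends as a free hydroxyl. The 3Z geometry keeps the terminal methyl outside the s-cis conformer, and the low reactivity of the β-methyl ynoate is met by working neat, hot and with an excess of 5, part of which the released methanol will consume.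

Step 5
Reactants: 10 methyl 2,4-dihydroxy-3,6-dimethylbenzoate (atraric acid)
Product: 11 methyl 5-chloro-2,4-dihydroxy-3,6-dimethylbenzoate
Conditions: SO2Cl2 (1.0 equiv), CH2Cl2-Et2O, 0 °C to rt
Reagents that add atoms: sulfuryl chloride, O=S(=O)(Cl)Cl
Why: This is an electrophilic aromatic chlorination at C5', the only unsubstituted ring carbon, which is ortho to the 4'-OH and para to the 2'-OH, and one equivalent of reagent in the cold avoids ipso attack and dearomatisation.

Step 6
Reactants: 11 methyl 5-chloro-2,4-dihydroxy-3,6-dimethylbenzoate
Product: 12 methyl 5-chloro-2-hydroxy-4-methoxy-3,6-dimethylbenzoate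
Conditions: MeI (1.05 equiv), K2CO3 (1.1 equiv), acetone, rt to 40 °C
Reagents that add atoms: iodomethane, CI
Why: In this Williamson ether synthesis the 2'-OH is locked in a hydrogen bond to the ester carbonyl and is the weaker acid, so K2CO3 ionises the 4'-OH (made more acidic by the neighbouring chlorine) and one equivalent of MeI alkylates only there.

Step 7
Reactants: 12 methyl 5-chloro-2-hydroxy-4-methoxy-3,6-dimethylbenzoate
Product: 14 5-chloro-2-hydroxy-4-methoxy-3,6-dimethylbenzoic acid, via dipotassium salt 13 (not isolated)
Conditions: KOH (excess), DMSO-H2O, 90 °C; then 2 M HCl, 0 °C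
Reagents that add atoms: potassium hydroxide, [K+].[OH-]
Why: Saponification of a di-ortho-substituted salicylate needs the poorly solvated hydroxide of aqueous DMSO, the usual medium for hindered orsellinate-type esters, and acidification in the cold protects the electron-rich acid from decarboxylation.

Step 8
Reactants: 14 5-chloro-2-hydroxy-4-methoxy-3,6-dimethylbenzoic acid; 9 methyl 2,4-dihydroxy-3,5,6-trimethylbenzoate
Product: 16 3-hydroxy-4-(methoxycarbonyl)-2,5,6-trimethylphenyl 5-chloro-2-hydroxy-4-methoxy-3,6-dimethylbenzoate (target), via mixed trifluoroacetic anhydride 15 (not isolated)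
Conditions: (CF3CO)2O, toluene, 0 °C to rt; aq NaHCO3 work-up
Reagents that add atoms: none
Why: This mixed-anhydride esterification is the standard depside coupling, in which the donor-substituted aroyl carbon of 15 has enough acylium character to reach the C4 oxygen between two methyls, both chelated ortho hydroxyls (C2-OH and C2'-OH) stay out of the reaction, and the fully substituted ring B offers no site for Friedel-Crafts acylation.

**Compound list**

1 | methyl 3-oxopentanoate | CCC(=O)CC(=O)OC | starting material
2 | methyl 2-methyl-3-oxopentanoate (racemic) | CCC(=O)C(C)C(=O)OC | intermediate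
3 | methyl 2-methyl-3-(trimethylsilyloxy)pent-2-enoate (E/Z mixture) | CCC(O[Si](C)(C)C)=C(C)C(=O)OC | intermediate
4 | lithium 1-methoxy-2-methyl-3-(trimethylsilyloxy)penta-1,3-dien-1-olate (formed in situ) | CO/C([O-])=C(C)/C(O[Si](C)(C)C)=C/C.[Li+] | intermediate
5 | (1Z,3Z)-1-methoxy-2-methyl-1,3-bis(trimethylsilyloxy)penta-1,3-diene | CO/C(O[Si](C)(C)C)=C(C)/C(O[Si](C)(C)C)=C/C | intermediate
6 | methyl but-2-ynoate | CC#CC(=O)OC | starting material
7 | methyl 6-methoxy-2,3,5-trimethyl-4,6-bis(trimethylsilyloxy)cyclohexa-1,4-diene-1-carboxylate (formed in situ, diastereomer mixture) | COC(=O)C1=C(C)C(C)C(O[Si](C)(C)C)=C(C)C1(OC)O[Si](C)(C)C | intermediate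
8 | methyl 3,5,6-trimethyl-2,4-bis(trimethylsilyloxy)benzoate (formed in situ) | COC(=O)c1c(C)c(C)c(O[Si](C)(C)C)c(C)c1O[Si](C)(C)C | intermediate
9 | methyl 2,4-dihydroxy-3,5,6-trimethylbenzoate | COC(=O)c1c(C)c(C)c(O)c(C)c1O | intermediate
10 | methyl 2,4-dihydroxy-3,6-dimethylbenzoate (atraric acid) | COC(=O)c1c(C)cc(O)c(C)c1O | starting material
11 | methyl 5-chloro-2,4-dihydroxy-3,6-dimethylbenzoate | COC(=O)c1c(C)c(Cl)c(O)c(C)c1O | intermediate
12 | methyl 5-chloro-2-hydroxy-4-methoxy-3,6-dimethylbenzoate | COC(=O)c1c(C)c(Cl)c(OC)c(C)c1O | intermediate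
13 | dipotassium 5-chloro-4-methoxy-3,6-dimethyl-2-oxidobenzoate (formed in situ) | [K+].[K+].[O-]C(=O)c1c(C)c(Cl)c(OC)c(C)c1[O-] | intermediate
14 | 5-chloro-2-hydroxy-4-methoxy-3,6-dimethylbenzoic acid | OC(=O)c1c(C)c(Cl)c(OC)c(C)c1O | intermediate
15 | 5-chloro-2-hydroxy-4-methoxy-3,6-dimethylbenzoic trifluoroacetic anhydride (formed in situ) | O=C(OC(=O)C(F)(F)F)c1c(C)c(Cl)c(OC)c(C)c1O | intermediate
16 | 3-hydroxy-4-(methoxycarbonyl)-2,5,6-trimethylphenyl 5-chloro-2-hydroxy-4-methoxy-3,6-dimethylbenzoate (CNP0313903.0) | COC(=O)c1c(C)c(C)c(OC(=O)c2c(C)c(Cl)c(OC)c(C)c2O)c(C)c1O | target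

**Step count**

Total step count: 8.
Longest linear sequence: 5 steps (steps 1, 2, 3, 4 and 8). The ring A arm takes 4 steps (5, 6, 7 and 8).

**Steps most likely to fail**

**Step 4.**
- What may go wrong: addition to the β-methyl ynoate may be slower than thermal breakdown of the tetrasubstituted diene and its protodesilylation by the released methanol. After the first bond forms, silyl transfer may also stop the process at an open-chain conjugate adduct.
- Fallback, from 10 back to 9: ring B would not be built but taken from atraric acid. Rieche formylation of 10 (Cl2CHOMe, TiCl4, CH2Cl2, 0 °C) at its only free ring carbon should give methyl 5-formyl-2,4-dihydroxy-3,6-dimethylbenzoate F1. Hydrogenolysis of this ortho-hydroxy aldehyde to the methyl compound (H2, Pd/C, AcOH, rt) comes back to the route at 9.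

**Step 8.**
- What may go wrong: trifluoroacetylation of the hindered phenol, self-acylation through the free C2' hydroxyl, or acid-induced decarboxylation of 14 may outrun formation of the doubly hindered ester bond.
- Fallback, from 12 back to 16: this switches to a protected acid chloride under basic conditions.
  - The chelated hydroxyl would be masked (BnBr, K2CO3, DMF, 60 °C) to give methyl 2-(benzyloxy)-5-chloro-4-methoxy-3,6-dimethylbenzoate F2.
  - Saponification (KOH, DMSO-H2O, 90 °C) would give 2-(benzyloxy)-5-chloro-4-methoxy-3,6-dimethylbenzoic acid F3.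
  - Treatment with (COCl)2 and catalytic DMF in CH2Cl2 would give 2-(benzyloxy)-5-chloro-4-methoxy-3,6-dimethylbenzoyl chloride F4.
  - Acylation of 9 at its more acidic C4 hydroxyl (NaH, 1 equiv, THF, 0 °C to rt) should give 3-hydroxy-4-(methoxycarbonyl)-2,5,6-trimethylphenyl 2-(benzyloxy)-5-chloro-4-methoxy-3,6-dimethylbenzoate F5.
  - Brief hydrogenolysis (H2, Pd/C, EtOAc, rt), under which the flanked aryl chloride should persist, comes back at 16.

**Step 3.**
- What may go wrong: competing C-silylation, hydrolysis of the doubly silylated diene during isolation, or formation of the 3E isomer, whose inward methyl blocks the s-cis conformer, may leave too little reactive diene.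
- Fallback, from 2 back to 9: this replaces the C3 silyl ether with a robust methyl ether and pays with a final demethylation.
  - Enol ether formation (HC(OMe)3, catalytic H2SO4, MeOH, then distillation) would give methyl 3-methoxy-2-methylpent-2-enoate F6.
  - γ-Deprotonation and O-silylation (LiN(iPr)2, THF, -78 °C; TMSCl) would give (1Z,3Z)-1,3-dimethoxy-2-methyl-1-(trimethylsilyloxy)penta-1,3-diene F7.
  - Heating with 6 as in step 4, followed by dilute HCl, should give methyl 2-hydroxy-4-methoxy-3,5,6-trimethylbenzoate F8.
  - Cleavage of the doubly flanked aryl methyl ether (BBr3, CH2Cl2, -78 to 0 °C) comes back at 9.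

**Further compounds**

F1 | step 4 | methyl 5-formyl-2,4-dihydroxy-3,6-dimethylbenzoate | COC(=O)c1c(C)c(C=O)c(O)c(C)c1O
F2 | step 8 | methyl 2-(benzyloxy)-5-chloro-4-methoxy-3,6-dimethylbenzoate | COC(=O)c1c(C)c(Cl)c(OC)c(C)c1OCc1ccccc1
F3 | step 8 | 2-(benzyloxy)-5-chloro-4-methoxy-3,6-dimethylbenzoic acid | OC(=O)c1c(C)c(Cl)c(OC)c(C)c1OCc1ccccc1
F4 | step 8 | 2-(benzyloxy)-5-chloro-4-methoxy-3,6-dimethylbenzoyl chloride | ClC(=O)c1c(C)c(Cl)c(OC)c(C)c1OCc1ccccc1
F5 | step 8 | 3-hydroxy-4-(methoxycarbonyl)-2,5,6-trimethylphenyl 2-(benzyloxy)-5-chloro-4-methoxy-3,6-dimethylbenzoate | COC(=O)c1c(C)c(C)c(OC(=O)c2c(C)c(Cl)c(OC)c(C)c2OCc2ccccc2)c(C)c1O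
F6 | step 3 | methyl 3-methoxy-2-methylpent-2-enoate (E/Z mixture) | CCC(OC)=C(C)C(=O)OC
F7 | step 3 | (1Z,3Z)-1,3-dimethoxy-2-methyl-1-(trimethylsilyloxy)penta-1,3-diene | CO/C(O[Si](C)(C)C)=C(C)/C(OC)=C/C
F8 | step 3 | methyl 2-hydroxy-4-methoxy-3,5,6-trimethylbenzoate | COC(=O)c1c(C)c(C)c(OC)c(C)c1O
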